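The route rests on making the O3–acetyl ester bond and the C5–H bond together. The feature exploited is the 3,5-anti diol of the C1–C7 chain, esterified at O3 (on the side of the 3,4-dihydroxyphenyl ring) yet free at O5 (on the side of the 4-hydroxyphenyl ring). The two carbinols sit in nearly identical surroundings, so no acylating agent could choose between them. A SmI2-catalysed Evans–Tishchenko reaction of acetaldehyde with an (S)-β-hydroxy ketone (C3–OH, C5=O, all phenols benzylated) reduces C5 anti to C3 and acetylates O3 in one operation. This ketone comes from a Noyori-reduced β-keto ester through its Weinreb amide and a 2-arylethyl Grignard reagent; hydrogenolysis then frees the phenols.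

Key step: step 10

Remark on the chemistry: the heptane chain is numbered from the carbon bonded to the 3,4-dihydroxyphenyl ring (C1) to the carbon bonded to the 4-hydroxyphenyl ring (C7). The target is then the (3S,5S)-3-acetate, which is the anti diol. The labels C1–C7, O3 and O5 keep this meaning in every intermediate, whatever its systematic name.

Step 1
Reactants: 1 3,4-bis(benzyloxy)benzaldehyde
Product: 2 [3,4-bis(benzyloxy)phenyl]methanol
Conditions: NaBH4, MeOH/THF, 0 °C to rt
Reagents that add atoms: none
Why: Borohydride reduction of an aromatic aldehyde to the benzylic alcohol is chemoselective and leaves the aryl benzyl ethers alone.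

Step 2
Reactants: 2 [3,4-bis(benzyloxy)phenyl]methanol
Product: 3 1,2-bis(benzyloxy)-4-(chloromethyl)benzene (3,4-bis(benzyloxy)benzyl chloride)
Conditions: SOCl2, CH2Cl2, 0 °C to rt; evaporated and used at once
Reagents that add atoms: thionyl chloride, ClS(Cl)=O
Why: Deoxychlorination of an electron-rich benzylic alcohol through its chlorosulfite is fast, and the labile chloride is carried on without chromatography.

Step 3
Reactants: 3 1,2-bis(benzyloxy)-4-(chloromethyl)benzene, 4 methyl acetoacetate
Product: 6 methyl 5-[3,4-bis(benzyloxy)phenyl]-3-oxopentanoate, via methyl acetoacetate dianion 5 (not isolated)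
Conditions: 4 (1.15 equiv), NaH, THF, 0 °C; n-BuLi, 0 °C; then 3, 0 °C to rt; cold 1 M HCl
Reagents that add atoms: none
Why: In this acetoacetate dianion alkylation the terminal (γ) carbanion is the more nucleophilic site, so SN2 displacement of the benzylic chloride forms the C1–C2 bond and the β-keto ester is released on acidic quench.

Step 4
Reactants: 6 methyl 5-[3,4-bis(benzyloxy)phenyl]-3-oxopentanoate
Product: 7 methyl (S)-5-[3,4-bis(benzyloxy)phenyl]-3-hydroxypentanoate
Conditions: RuCl2[(S)-BINAP] (0.5 mol %, divalent ruthenium), H2 (4–10 atm), degassed MeOH, 50 °C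
Reagents that add atoms: none
Why: In this Noyori asymmetric hydrogenation the ester carbonyl chelates ruthenium and the (S)-BINAP ligand directs hydride to one ketone face, which should set C3 as S in the sense established for simple alkyl β-keto esters, while the benzyl ethers are inert to the homogeneous catalyst.

Step 5
Reactants: 7 methyl (S)-5-[3,4-bis(benzyloxy)phenyl]-3-hydroxypentanoate
Product: 8 (S)-5-[3,4-bis(benzyloxy)phenyl]-3-hydroxy-N-methoxy-N-methylpentanamide
Conditions: MeNHOMe·HCl (2 equiv), i-PrMgCl (5 equiv), THF, −20 to 0 °C; aq. NH4Cl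
Reagents that add atoms: N,O-dimethylhydroxylamine hydrochloride, CNOC.Cl
Why: Direct ester aminolysis by the chloromagnesium amide of N,O-dimethylhydroxylamine (Weinreb amide formation) tolerates the hydroxyl as its magnesium alkoxide and cannot disturb the carbinol stereocentre.

Step 6
Reactants: 9 2-(4-hydroxyphenyl)ethanol (tyrosol)
Product: 10 2-[4-(benzyloxy)phenyl]ethanol
Conditions: BnBr (1.05 equiv), K2CO3, acetone, reflux
Reagents that add atoms: benzyl bromide, BrCc1ccccc1
Why: In this Williamson etherification the carbonate base ionises only the phenol, so the primary alcohol stays free.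

Step 7
Reactants: 10 2-[4-(benzyloxy)phenyl]ethanol
Product: 11 1-(benzyloxy)-4-(2-bromoethyl)benzene
Conditions: CBr4, PPh3, CH2Cl2, 0 °C to rt
Reagents that add atoms: carbon tetrabromide, BrC(Br)(Br)Br
Why: The Appel reaction turns the primary alcohol into the bromide under neutral conditions through an alkoxyphosphonium salt and does not touch the benzyl ether.

Step 8
Reactants: 11 1-(benzyloxy)-4-(2-bromoethyl)benzene
Product: 12 2-[4-(benzyloxy)phenyl]ethylmagnesium bromide (titrated THF solution)
Conditions: Mg turnings (I2 crystal), THF, slow addition, rt to 40 °C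
Reagents that add atoms: magnesium, [Mg]
Why: Oxidative insertion of magnesium into a primary alkyl bromide (Grignard formation) is routine, and slow addition at moderate dilution should limit Wurtz homocoupling.

Step 9
Reactants: 8 (S)-5-[3,4-bis(benzyloxy)phenyl]-3-hydroxy-N-methoxy-N-methylpentanamide, 12 2-[4-(benzyloxy)phenyl]ethylmagnesium bromide
Product: 14 (S)-7-[3,4-bis(benzyloxy)phenyl]-1-[4-(benzyloxy)phenyl]-5-hydroxyheptan-3-one, via magnesium-chelated tetrahedral adduct 13 (not isolated)
Conditions: 12 (3.2 equiv), THF, −20 to 0 °C; poured into cold aq. NH4Cl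
Reagents that add atoms: none
Why: Grignard acylation of a Weinreb amide stops at the ketone because the N-methoxy magnesium chelate 13 persists until the quench, the first equivalent of reagent only deprotonating the hydroxyl, so the C5–C6 bond forms and the free β-hydroxy ketone never meets base.

Step 10
Reactants: 14 (S)-7-[3,4-bis(benzyloxy)phenyl]-1-[4-(benzyloxy)phenyl]-5-hydroxyheptan-3-one, 15 acetaldehyde
Product: 17 (3S,5S)-1-[3,4-bis(benzyloxy)phenyl]-7-[4-(benzyloxy)phenyl]-5-hydroxyheptan-3-yl acetate, via samarium-bound hemiacetal 16 (not isolated)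
Conditions: SmI2 (0.3 equiv, 0.1 M in THF; divalent samarium), freshly distilled CH3CHO (8 equiv), THF, −10 °C, dark, argon; cold aq. NaHCO3 as soon as 14 is consumed; rapid chromatography on buffered silica
Reagents that add atoms: none
Why: The active catalyst is a trivalent samarium alkoxide, generated when SmI2 (divalent samarium) reduces a little acetaldehyde; it chelates 14 through O3–H and the C5 carbonyl, O3 adds to an acetaldehyde molecule to give the samarium-bound hemiacetal 16, and the hemiacetal C–H is handed to C5 as hydride inside a chair-like six-membered transition state, so that the hemiacetal carbon ends as the acetyl carbonyl on O3 and C5 becomes a free carbinol. The closest known reaction type is this very one, the SmI2-catalysed Evans–Tishchenko reduction of acyclic β-hydroxy ketones with aliphatic aldehydes, an intramolecular Tishchenko redox esterification. No ring is closed, since the cyclic array exists only in the transition state. The new C5 stereocentre is set by substrate control from the C3 carbinol: in the samarium-bridged chair both chain arms lie equatorial and the ketone oxygen axial, which places the hydride on the face that leads to the 1,3-anti product, hence 5S from 3S. The step needs anti diastereoselectivity and esterification of O3 alone; both follow because O3 is the only oxygen that can carry the hydride donor, and because 14 is an open chain with no substituent next to the ketone and no donor group competing for samarium once every phenol is benzylated. Acetyl migration to O5, the one threat to the regiochemistry, should be held back by the low temperature, the cold neutral quench and prompt purification.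

Step 11
Reactants: 17 (3S,5S)-1-[3,4-bis(benzyloxy)phenyl]-7-[4-(benzyloxy)phenyl]-5-hydroxyheptan-3-yl acetate
Product: 18 (3S,5S)-1-(3,4-dihydroxyphenyl)-5-hydroxy-7-(4-hydroxyphenyl)heptan-3-yl acetate (target)
Conditions: H2 (1 atm), 10% Pd/C (zerovalent palladium), neutral EtOAc, rt, stopped at full conversion; filtered and concentrated cold under argon
Reagents that add atoms: none
Why: Catalytic hydrogenolysis of the three aryl benzyl ethers is neutral and should leave the secondary acetate, the free carbinol and both stereocentres untouched, a short run in an aprotic neutral solvent giving the acetyl group little chance to move.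

Compound list
1 | 3,4-bis(benzyloxy)benzaldehyde | O=Cc1ccc(OCc2ccccc2)c(OCc2ccccc2)c1 | starting material
2 | [3,4-bis(benzyloxy)phenyl]methanol | OCc1ccc(OCc2ccccc2)c(OCc2ccccc2)c1 | intermediate
3 | 1,2-bis(benzyloxy)-4-(chloromethyl)benzene | ClCc1ccc(OCc2ccccc2)c(OCc2ccccc2)c1 | intermediate
4 | methyl acetoacetate | COC(=O)CC(C)=O | starting material
5 | sodium lithium dianion (dienolate) of methyl acetoacetate | COC([O-])=CC(=C)[O-].[Na+].[Li+] | intermediate
6 | methyl 5-[3,4-bis(benzyloxy)phenyl]-3-oxopentanoate | COC(=O)CC(=O)CCc1ccc(OCc2ccccc2)c(OCc2ccccc2)c1 | intermediate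
7 | methyl (S)-5-[3,4-bis(benzyloxy)phenyl]-3-hydroxypentanoate | COC(=O)C[C@@H](O)CCc1ccc(OCc2ccccc2)c(OCc2ccccc2)c1 | intermediate
8 | (S)-5-[3,4-bis(benzyloxy)phenyl]-3-hydroxy-N-methoxy-N-methylpentanamide | CON(C)C(=O)C[C@@H](O)CCc1ccc(OCc2ccccc2)c(OCc2ccccc2)c1 | intermediate
9 | 2-(4-hydroxyphenyl)ethanol (tyrosol) | OCCc1ccc(O)cc1 | starting material
10 | 2-[4-(benzyloxy)phenyl]ethanol | OCCc1ccc(OCc2ccccc2)cc1 | intermediate
11 | 1-(benzyloxy)-4-(2-bromoethyl)benzene | BrCCc1ccc(OCc2ccccc2)cc1 | intermediate
12 | 2-[4-(benzyloxy)phenyl]ethylmagnesium bromide | Br[Mg]CCc1ccc(OCc2ccccc2)cc1 | intermediate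
13 | bis(bromomagnesium) salt of the tetrahedral adduct of 8 and 12 (N-methoxy-N-methyl hemiaminal alkoxide at C5, alkoxide at O3; the C5 configuration is not defined) | CON(C)C(O[Mg]Br)(CCc1ccc(OCc2ccccc2)cc1)C[C@@H](O[Mg]Br)CCc1ccc(OCc2ccccc2)c(OCc2ccccc2)c1 | intermediate
14 | (S)-7-[3,4-bis(benzyloxy)phenyl]-1-[4-(benzyloxy)phenyl]-5-hydroxyheptan-3-one | O[C@@H](CCc1ccc(OCc2ccccc2)c(OCc2ccccc2)c1)CC(=O)CCc1ccc(OCc2ccccc2)cc1 | intermediate
15 | acetaldehyde | CC=O | starting material
16 | hemiacetal of O3 of 14 with acetaldehyde, bound to samarium in the flask and drawn here metal-free (the hemiacetal carbon configuration is not defined) | CC(O)O[C@@H](CCc1ccc(OCc2ccccc2)c(OCc2ccccc2)c1)CC(=O)CCc1ccc(OCc2ccccc2)cc1 | intermediate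
17 | (3S,5S)-1-[3,4-bis(benzyloxy)phenyl]-7-[4-(benzyloxy)phenyl]-5-hydroxyheptan-3-yl acetate | CC(=O)O[C@@H](CCc1ccc(OCc2ccccc2)c(OCc2ccccc2)c1)C[C@@H](O)CCc1ccc(OCc2ccccc2)cc1 | intermediate
18 | (3S,5S)-1-(3,4-dihydroxyphenyl)-5-hydroxy-7-(4-hydroxyphenyl)heptan-3-yl acetate | CC(=O)O[C@@H](CCc1ccc(O)c(O)c1)C[C@@H](O)CCc1ccc(O)cc1 | target

Total step count: 11
Longest linear sequence: 8 steps (steps 1–5, 9, 10 and 11, from compound 1); the tyrosol branch (steps 6–8) joins at step 9.

Steps most likely to fail

1. Step 10. Acetaldehyde may be consumed by self-aldol and Tishchenko dimerisation faster than it forms the tethered hemiacetal, so that hydride transfer stalls. The acetyl group may also wander from O3 to O5 during the reaction or on silica, which would erase the regiochemistry. The fallback keeps the redox esterification but uses the ester only as a temporary marker of O3. Setting out from 14, the same SmI2-catalysed reduction is run with non-enolisable benzaldehyde and should give the far less migration-prone (3S,5S)-1-[3,4-bis(benzyloxy)phenyl]-7-[4-(benzyloxy)phenyl]-5-hydroxyheptan-3-yl benzoate F1. O5 is then benzylated under neutral conditions (2-benzyloxy-1-methylpyridinium triflate, MgO, PhCF3, 85 °C) to give (3S,5S)-5-(benzyloxy)-1-[3,4-bis(benzyloxy)phenyl]-7-[4-(benzyloxy)phenyl]heptan-3-yl benzoate F2. Methanolysis of the benzoate (K2CO3, MeOH) frees O3 in (3S,5S)-5-(benzyloxy)-1-[3,4-bis(benzyloxy)phenyl]-7-[4-(benzyloxy)phenyl]heptan-3-ol F3. Ordinary acetylation (Ac2O, pyridine, DMAP) gives (3S,5S)-5-(benzyloxy)-1-[3,4-bis(benzyloxy)phenyl]-7-[4-(benzyloxy)phenyl]heptan-3-yl acetate F4. Hydrogenolysis of all four benzyl ethers (H2, Pd/C, EtOAc) then rejoins the route at the target 18.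

2. Step 11. The acetyl group may shift across the 1,3-diol on a slightly acidic catalyst surface or during a sluggish reaction, the hydrogenolysis may stall through catalyst poisoning, and the freed catechol may oxidise in air during isolation. The fallback removes the benzyl groups without hydrogen or a metal surface. Setting out from 17, Lewis-acid dealkylation with BCl3 in the presence of pentamethylbenzene as a benzyl-cation scavenger (CH2Cl2, −78 °C, quenched at −78 °C with CHCl3/MeOH) should cleave the three aryl benzyl ethers while esters survive. O5 stays tied up as a chloroborate until the quench and so cannot attack the acetate. This leads directly to 18 and makes no new compound.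

3. Step 9. The acylation may stop short because the magnesium alkoxide of 8 aggregates or precipitates, because reagent is lost to Wurtz-coupled material, or because the amide is deprotonated at its α-carbon instead of being attacked. The fallback masks the hydroxyl first. Setting out from 8, silylation (TESCl, imidazole, CH2Cl2) gives (S)-5-[3,4-bis(benzyloxy)phenyl]-N-methoxy-N-methyl-3-[(triethylsilyl)oxy]pentanamide F5. This needs only a slight excess of 12 (THF, 0 °C) and should give (S)-7-[3,4-bis(benzyloxy)phenyl]-1-[4-(benzyloxy)phenyl]-5-[(triethylsilyl)oxy]heptan-3-one F6. Mild acidic desilylation (AcOH/THF/H2O, rt) returns the route at 14.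

Further compounds
F1 | step 10 | (3S,5S)-1-[3,4-bis(benzyloxy)phenyl]-7-[4-(benzyloxy)phenyl]-5-hydroxyheptan-3-yl benzoate | O=C(O[C@@H](CCc1ccc(OCc2ccccc2)c(OCc2ccccc2)c1)C[C@@H](O)CCc1ccc(OCc2ccccc2)cc1)c1ccccc1
F2 | step 10 | (3S,5S)-5-(benzyloxy)-1-[3,4-bis(benzyloxy)phenyl]-7-[4-(benzyloxy)phenyl]heptan-3-yl benzoate | O=C(O[C@@H](CCc1ccc(OCc2ccccc2)c(OCc2ccccc2)c1)C[C@@H](OCc1ccccc1)CCc1ccc(OCc2ccccc2)cc1)c1ccccc1
F3 | step 10 | (3S,5S)-5-(benzyloxy)-1-[3,4-bis(benzyloxy)phenyl]-7-[4-(benzyloxy)phenyl]heptan-3-ol | O[C@@H](CCc1ccc(OCc2ccccc2)c(OCc2ccccc2)c1)C[C@@H](OCc1ccccc1)CCc1ccc(OCc2ccccc2)cc1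
F4 | step 10 | (3S,5S)-5-(benzyloxy)-1-[3,4-bis(benzyloxy)phenyl]-7-[4-(benzyloxy)phenyl]heptan-3-yl acetate | CC(=O)O[C@@H](CCc1ccc(OCc2ccccc2)c(OCc2ccccc2)c1)C[C@@H](OCc1ccccc1)CCc1ccc(OCc2ccccc2)cc1
F0 | step 11 | none | none
F5 | step 9 | (S)-5-[3,4-bis(benzyloxy)phenyl]-N-methoxy-N-methyl-3-[(triethylsilyl)oxy]pentanamide | CON(C)C(=O)C[C@@H](O[Si](CC)(CC)CC)CCc1ccc(OCc2ccccc2)c(OCc2ccccc2)c1
F6 | step 9 | (S)-7-[3,4-bis(benzyloxy)phenyl]-1-[4-(benzyloxy)phenyl]-5-[(triethylsilyl)oxy]heptan-3-one | CC[Si](CC)(CC)O[C@@H](CCc1ccc(OCc2ccccc2)c(OCc2ccccc2)c1)CC(=O)CCc1ccc(OCc2ccccc2)cc1
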